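The bicyclo[3.2.1]oct-2-en-8-one is cut at C5–C8, leaving the seven-membered ring C1–C7 with C8 as a one-carbon handle on C1. Its C3–C4–C5 segment carries three adjacent oxygens, the imprint of a 1,3-dimethoxy-2-oxyallyl cation. One catalytic enantioselective (4+3) cycloaddition therefore joins that cation, released from silyl enol ether acetal 10, to the termini of the (E)-1-aryl-2-(silyloxymethyl)butadiene 5, forming C2–C3, C5–C6, the ring and the C6 stereocentre from which all others follow. Afterwards C7 methyl and C1 allyl are added across an enal, a transannular aldol closes C5–C8, and C2=C3, the C4 acetate and the C8 ketone are adjusted.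

Key step: step 7

Remark: in the discussion and in the names of the bicyclic compounds 16–23 the ring carbons keep the locants of the target (C1 allyl bridgehead, C2, C3, C4, C5 methoxy bridgehead, C6 aryl, C7 methyl, C8 bridge carbon).
Assumption: C3 and C5 in 11–15, C3 in 16–17 and the C8 carbinol centre in 16–22 are drawn as the epimers expected to predominate; each is erased later (C5 in step 12, C3 in step 13, C8 in step 18), so mixtures at these centres are carried on.
Assumption: whichever antipode of the squaramide delivers the 3R adduct 11 is the one to be used.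
Remark: C4 is reduced and acetylated while C8 is still a silyl-protected carbinol, because a strained bridging C8 ketone would compete with the C4 enone for hydride.

Step 1
Reactants: 1 5-ethynyl-1,2,3-trimethoxybenzene
Product: 2 (E)-4,4,5,5-tetramethyl-2-[2-(3,4,5-trimethoxyphenyl)ethenyl]-1,3,2-dioxaborolane
Conditions: pinacolborane (1.1 equiv), Cp2Zr(H)Cl (5 mol %), Et3N (10 mol %), neat, 60 °C
Reagents that add atoms: pinacolborane, CC1(C)OBOC1(C)C
Why: Zirconocene-catalysed hydroboration of a terminal arylalkyne is a syn, anti-Markovnikov addition and should give only the (E)-alkenylboronate.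

Step 2
Reactants: 3 2-bromoprop-2-en-1-ol
Product: 4 [(2-bromoprop-2-en-1-yl)oxy](tert-butyl)dimethylsilane
Conditions: TBSCl, imidazole, CH2Cl2, 0 °C to rt
Reagents that add atoms: tert-butyldimethylsilyl chloride, CC(C)(C)[Si](C)(C)Cl
Why: Imidazole-mediated silylation of a primary alcohol is routine and leaves the vinyl bromide untouched.

Step 3
Reactants: 2 (E)-alkenylboronate; 4 2-bromoallyl silyl ether
Product: 5 (E)-tert-butyldimethyl{[2-methylidene-4-(3,4,5-trimethoxyphenyl)but-3-en-1-yl]oxy}silane
Conditions: Pd(PPh3)4 (5 mol %), K2CO3 (3 equiv), 1,4-dioxane/H2O 4:1, 80 °C, trace BHT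
Reagents that add atoms: none
Why: Suzuki–Miyaura coupling of an alkenyl bromide with an alkenylboronate proceeds with retention at both alkene carbons, so the (E)-1-aryl-2-substituted diene should result.

Step 4
Reactants: 6 methyl methoxyacetate; 7 methyl dimethoxyacetate
Product: 8 methyl 2,4,4-trimethoxy-3-oxobutanoate
Conditions: NaH (2.2 equiv), 7 (2 equiv), THF, reflux, slow addition of 6; AcOH quench
Reagents that add atoms: none
Why: Crossed Claisen condensation in which the enolate of 6 is formed at low concentration in an excess of the electrophilic ester 7, whose acetal C–H is hardly enolised, and deprotonation of the β-keto ester drives the equilibrium.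

Step 5
Reactants: 8 methyl 2,4,4-trimethoxy-3-oxobutanoate
Product: 9 1,1,3-trimethoxypropan-2-one
Conditions: NaCl, H2O (2 equiv), DMSO, 140 °C
Reagents that add atoms: none
Why: Krapcho dealkoxycarbonylation of a β-keto ester runs under near-neutral conditions and therefore spares the dimethyl acetal, which aqueous acid would not.

Step 6
Reactants: 9 1,1,3-trimethoxypropan-2-one
Product: 10 (Z)-triethyl[(1,3,3-trimethoxyprop-1-en-2-yl)oxy]silane
Conditions: Et3SiOTf (1.1 equiv), Et3N (1.5 equiv), Et2O, 0 °C
Reagents that add atoms: triethylsilyl trifluoromethanesulfonate, CC[Si](CC)(CC)OS(=O)(=O)C(F)(F)F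
Why: Soft enolisation with a silyl triflate and triethylamine removes a proton from the less hindered CH2OMe side, not from the acetal CH, and should give the trisubstituted (Z)-enol ether (either geometry would ionise to the same cation).

Step 7
Reactants: 5 (E)-aryl diene; 10 silyl enol ether acetal
Product: 11 (2S,3R,7R)-5-{[(tert-butyldimethylsilyl)oxy]methyl}-2,7-dimethoxy-3-(3,4,5-trimethoxyphenyl)cyclohept-4-en-1-one
Conditions: 3-{[3,5-bis(trifluoromethyl)phenyl]amino}-4-({3,3-dimethyl-1-oxo-1-[2-(phenanthren-9-yl)pyrrolidin-1-yl]butan-2-yl}amino)cyclobut-3-ene-1,2-dione (10 mol %; the unlike diastereomer, as the antipode that gives the 3R adduct), Et3SiOTf (10 mol %), 10 (1.5 equiv), toluene/CH2Cl2, −78 °C; Et3N quench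
Reagents that add atoms: none
Why: Proposed new method: the silyl triflate, activated by binding of its triflate to the squaramide, ionises the dimethyl acetal of 10 to a symmetric 1,3-dimethoxy-2-(triethylsilyloxy)allyl cation held in a chiral ion pair, which adds across the s-cis diene of 5 in concert or stepwise (C2–C3 first, then collapse of the aryl-stabilised allyl cation onto the silyl enol ether to form C5–C6), after which the oxocarbenium ion returns its silyl group to triflate and Et3SiOMe is the only by-product. The closest known reactions are the silyl-triflate-promoted (4+3) cycloadditions of alkoxy-substituted 2-silyloxyallyl cations with 1,3-dienes, which give racemates, and the squaramide/silyl-triflate-catalysed enantioselective (4+3) additions of such cations to furans; the untested element is enantiocontrol with an acyclic 1-aryldiene. The seven-membered ring closes by intermolecular (4+3) annulation, its second bond forming as a 7-endo attack of the enol ether carbon on the benzylic terminus of the allyl cation. C6 (ring position 3 of 11) is set by the catalyst as the ion-paired cation meets the diene, whereas the two methoxy-bearing carbons arise cis from the W-shaped cation, stay epimerisable and do not matter. The step needs (4+3) closure in preference to (3+2) or Friedel–Crafts closure and needs no regiocontrol: the cation is symmetric, the CH2OTBS group on C1 raises the s-cis population of the diene, and the trimethoxyphenyl group localises the charge at C6 so that the ring closes there.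

Step 8
Reactants: 11 silyl-protected cycloheptenone
Product: 12 (2S,3R,7R)-5-(hydroxymethyl)-2,7-dimethoxy-3-(3,4,5-trimethoxyphenyl)cyclohept-4-en-1-one
Conditions: HF·pyridine, pyridine, THF, 0 °C to rt
Reagents that add atoms: none
Why: Buffered fluoride cleaves the primary silyl ether without the basic conditions that would promote aldol chemistry of the α,α'-dimethoxy ketone.

Step 9
Reactants: 12 allylic alcohol
Product: 13 (3R,4S,6R)-4,6-dimethoxy-5-oxo-3-(3,4,5-trimethoxyphenyl)cyclohept-1-ene-1-carbaldehyde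
Conditions: MnO2 (15 equiv), CH2Cl2, rt
Reagents that add atoms: none
Why: Manganese dioxide oxidises the allylic primary alcohol selectively to the enal under neutral conditions, which avoids γ-deprotonation at the benzylic C6 stereocentre.

Step 10
Reactants: 13 enal
Product: 14 (2S,3R,4S,5E,7R)-2,7-dimethoxy-4-methyl-3-(3,4,5-trimethoxyphenyl)-5-{[(trimethylsilyl)oxy]methylidene}cycloheptan-1-one
Conditions: Me2CuLi (from CuI and MeLi, 1.5 equiv), TMSCl (3 equiv), THF, −78 °C; Et3N, aq. NaHCO3; used crude
Reagents that add atoms: lithium dimethylcuprate, [Li+].C[Cu-]C; chlorotrimethylsilane, C[Si](C)(C)Cl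
Why: Chlorosilane-accelerated cuprate conjugate addition to the enal should outrun attack at the C4 ketone, the methyl group entering C7 on the face opposite the adjacent C6 aryl group while the enolate is captured in situ as the silyl enol ether.

Step 11
Reactants: 14 aldehyde silyl enol ether
Product: 15 (1R,2S,3R,4S,6R)-4,6-dimethoxy-2-methyl-5-oxo-1-(prop-2-en-1-yl)-3-(3,4,5-trimethoxyphenyl)cycloheptane-1-carbaldehyde
Conditions: allyl methyl carbonate (2 equiv), Pd2(dba)3 (2.5 mol %), dppe (10 mol %), THF, 65 °C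
Reagents that add atoms: allyl methyl carbonate, C=CCOC(=O)OC
Why: Tsuji-type palladium-catalysed allylation of a silyl enol ether with an allyl carbonate: the methoxide released on ionisation of the carbonate desilylates 14 to a palladium enolate, which couples with the π-allyl ligand at C1 on the face anti to the vicinal C7 methyl group and so forms the quaternary centre without a free basic enolate.

Step 12
Reactants: 15 keto aldehyde
Product: 16 (1R,3S,5R,6R,7S,8R)-8-hydroxy-3,5-dimethoxy-7-methyl-1-(prop-2-en-1-yl)-6-(3,4,5-trimethoxyphenyl)bicyclo[3.2.1]octan-4-one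
Conditions: K2CO3 (0.5 equiv), MeOH, 0 °C to rt
Reagents that add atoms: none
Why: Transannular aldol addition of the C4 ketone enolate at C5 to the non-enolisable C8 aldehyde (five-membered ring closure), in which enolisation towards C3 is unproductive and reversible and the C5 configuration is dictated by the one-carbon bridge, which can only span the ring face that carries C8.

Step 13
Reactants: 16 β-hydroxy ketone
Product: 18 (1R,5R,6R,7S,8R)-3,5-dimethoxy-7-methyl-1-(prop-2-en-1-yl)-4,8-bis[(triethylsilyl)oxy]-6-(3,4,5-trimethoxyphenyl)bicyclo[3.2.1]oct-3-ene, via C8 triethylsilyl ether 17 (not isolated)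
Conditions: Et3SiOTf (2.5 equiv), Et3N (4 equiv), CH2Cl2, 0 °C to rt
Reagents that add atoms: triethylsilyl trifluoromethanesulfonate, CC[Si](CC)(CC)OS(=O)(=O)C(F)(F)F
Why: Silyl triflate and amine first cap the C8 hydroxyl, which blocks retro-aldol cleavage, and then enolise the ketone in the only direction left open, towards C3, because C5 is quaternary.

Step 14
Reactants: 18 bis-silyl compound
Product: 19 (1S,5R,6R,7S,8R)-3,5-dimethoxy-7-methyl-1-(prop-2-en-1-yl)-8-[(triethylsilyl)oxy]-6-(3,4,5-trimethoxyphenyl)bicyclo[3.2.1]oct-2-en-4-one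
Conditions: Pd(OAc)2 (1.2 equiv), MeCN, rt to 40 °C
Reagents that add atoms: none
Why: Saegusa–Ito oxidation, in which palladation of the silyl enol ether at C3 and syn β-hydride elimination of a C2 hydrogen, the only β-hydrogen present, should give the C2=C3 α-methoxy enone.

Step 15
Reactants: 19 enone
Product: 20 (1S,4R,5S,6R,7S,8R)-3,5-dimethoxy-7-methyl-1-(prop-2-en-1-yl)-8-[(triethylsilyl)oxy]-6-(3,4,5-trimethoxyphenyl)bicyclo[3.2.1]oct-2-en-4-ol
Conditions: NaBH4 (1.5 equiv), CeCl3·7H2O (1.5 equiv), MeOH, −78 to 0 °C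
Reagents that add atoms: none
Why: Luche 1,2-reduction of the enone, with hydride reaching C4 from the face of the C8 bridge because the other face lies over the two-carbon bridge and under the endo C6 aryl group, so the hydroxyl should end up syn to C6–C7 (4R).

Step 16
Reactants: 20 allylic alcohol
Product: 21 (1S,4R,5S,6R,7S,8R)-3,5-dimethoxy-7-methyl-1-(prop-2-en-1-yl)-8-[(triethylsilyl)oxy]-6-(3,4,5-trimethoxyphenyl)bicyclo[3.2.1]oct-2-en-4-yl acetate
Conditions: Ac2O, pyridine, DMAP (cat.), CH2Cl2, rt
Reagents that add atoms: acetic anhydride, CC(=O)OC(C)=O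
Why: DMAP-catalysed acetylation of the only free hydroxyl group, with C4 untouched in configuration.

Step 17
Reactants: 21 silyl ether acetate
Product: 22 (1S,4R,5R,6R,7S,8R)-8-hydroxy-3,5-dimethoxy-7-methyl-1-(prop-2-en-1-yl)-6-(3,4,5-trimethoxyphenyl)bicyclo[3.2.1]oct-2-en-4-yl acetate
Conditions: HF·pyridine, pyridine, THF, 0 °C to rt
Reagents that add atoms: none
Why: Pyridine-buffered fluoride removes the triethylsilyl ether while sparing the allylic acetate and the methyl enol ether, and the trans-1,3 disposition of the two oxygens prevents acetyl migration.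

Step 18
Reactants: 22 hydroxy acetate
Product: 23 (1S,4R,5S,6R,7S)-3,5-dimethoxy-7-methyl-8-oxo-1-(prop-2-en-1-yl)-6-(3,4,5-trimethoxyphenyl)bicyclo[3.2.1]oct-2-en-4-yl acetate
Conditions: Dess–Martin periodinane (1.5 equiv), NaHCO3, CH2Cl2, rt
Reagents that add atoms: none
Why: Dess–Martin oxidation converts the hindered secondary C8 alcohol into the bridging ketone under buffered conditions, and no centre can epimerise because C1 and C5 are quaternary.

Compound list
1 | 5-ethynyl-1,2,3-trimethoxybenzene | C#Cc1cc(OC)c(OC)c(OC)c1 | starting material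
2 | (E)-4,4,5,5-tetramethyl-2-[2-(3,4,5-trimethoxyphenyl)ethenyl]-1,3,2-dioxaborolane | COc1cc(/C=C/B2OC(C)(C)C(C)(C)O2)cc(OC)c1OC | intermediate
3 | 2-bromoprop-2-en-1-ol | C=C(Br)CO | starting material
4 | [(2-bromoprop-2-en-1-yl)oxy](tert-butyl)dimethylsilane | C=C(Br)CO[Si](C)(C)C(C)(C)C | intermediate
5 | (E)-tert-butyldimethyl{[2-methylidene-4-(3,4,5-trimethoxyphenyl)but-3-en-1-yl]oxy}silane | C=C(CO[Si](C)(C)C(C)(C)C)/C=C/c1cc(OC)c(OC)c(OC)c1 | intermediate
6 | methyl methoxyacetate | COCC(=O)OC | starting material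
7 | methyl dimethoxyacetate | COC(OC)C(=O)OC | starting material
8 | methyl 2,4,4-trimethoxy-3-oxobutanoate (racemic, C2 labile) | COC(OC)C(=O)C(OC)C(=O)OC | intermediate
9 | 1,1,3-trimethoxypropan-2-one | COCC(=O)C(OC)OC | intermediate
10 | (Z)-triethyl[(1,3,3-trimethoxyprop-1-en-2-yl)oxy]silane | CO/C=C(\O[Si](CC)(CC)CC)C(OC)OC | intermediate
11 | (2S,3R,7R)-5-{[(tert-butyldimethylsilyl)oxy]methyl}-2,7-dimethoxy-3-(3,4,5-trimethoxyphenyl)cyclohept-4-en-1-one | CO[C@@H]1CC(CO[Si](C)(C)C(C)(C)C)=C[C@H](c2cc(OC)c(OC)c(OC)c2)[C@H](OC)C1=O | intermediate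
12 | (2S,3R,7R)-5-(hydroxymethyl)-2,7-dimethoxy-3-(3,4,5-trimethoxyphenyl)cyclohept-4-en-1-one | CO[C@@H]1CC(CO)=C[C@H](c2cc(OC)c(OC)c(OC)c2)[C@H](OC)C1=O | intermediate
13 | (3R,4S,6R)-4,6-dimethoxy-5-oxo-3-(3,4,5-trimethoxyphenyl)cyclohept-1-ene-1-carbaldehyde | CO[C@@H]1CC(C=O)=C[C@H](c2cc(OC)c(OC)c(OC)c2)[C@H](OC)C1=O | intermediate
14 | (2S,3R,4S,5E,7R)-2,7-dimethoxy-4-methyl-3-(3,4,5-trimethoxyphenyl)-5-{[(trimethylsilyl)oxy]methylidene}cycloheptan-1-one | CO[C@@H]1C/C(=C\O[Si](C)(C)C)[C@@H](C)[C@H](c2cc(OC)c(OC)c(OC)c2)[C@H](OC)C1=O | intermediate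
15 | (1R,2S,3R,4S,6R)-4,6-dimethoxy-2-methyl-5-oxo-1-(prop-2-en-1-yl)-3-(3,4,5-trimethoxyphenyl)cycloheptane-1-carbaldehyde | CO[C@@H]1C[C@@](CC=C)(C=O)[C@@H](C)[C@H](c2cc(OC)c(OC)c(OC)c2)[C@H](OC)C1=O | intermediate
16 | (1R,3S,5R,6R,7S,8R)-8-hydroxy-3,5-dimethoxy-7-methyl-1-(prop-2-en-1-yl)-6-(3,4,5-trimethoxyphenyl)bicyclo[3.2.1]octan-4-one | C=CC[C@]12C[C@H](OC)C(=O)[C@](OC)([C@@H]1O)[C@@H](c1cc(OC)c(OC)c(OC)c1)[C@@H]2C | intermediate
17 | (1R,3S,5R,6R,7S,8R)-3,5-dimethoxy-7-methyl-1-(prop-2-en-1-yl)-8-[(triethylsilyl)oxy]-6-(3,4,5-trimethoxyphenyl)bicyclo[3.2.1]octan-4-one | C=CC[C@]12C[C@H](OC)C(=O)[C@](OC)([C@@H]1O[Si](CC)(CC)CC)[C@@H](c1cc(OC)c(OC)c(OC)c1)[C@@H]2C | intermediate (not isolated)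
18 | (1R,5R,6R,7S,8R)-3,5-dimethoxy-7-methyl-1-(prop-2-en-1-yl)-4,8-bis[(triethylsilyl)oxy]-6-(3,4,5-trimethoxyphenyl)bicyclo[3.2.1]oct-3-ene | C=CC[C@]12CC(OC)=C(O[Si](CC)(CC)CC)[C@](OC)([C@@H]1O[Si](CC)(CC)CC)[C@@H](c1cc(OC)c(OC)c(OC)c1)[C@@H]2C | intermediate
19 | (1S,5R,6R,7S,8R)-3,5-dimethoxy-7-methyl-1-(prop-2-en-1-yl)-8-[(triethylsilyl)oxy]-6-(3,4,5-trimethoxyphenyl)bicyclo[3.2.1]oct-2-en-4-one | C=CC[C@]12C=C(OC)C(=O)[C@](OC)([C@@H]1O[Si](CC)(CC)CC)[C@@H](c1cc(OC)c(OC)c(OC)c1)[C@@H]2C | intermediate
20 | (1S,4R,5S,6R,7S,8R)-3,5-dimethoxy-7-methyl-1-(prop-2-en-1-yl)-8-[(triethylsilyl)oxy]-6-(3,4,5-trimethoxyphenyl)bicyclo[3.2.1]oct-2-en-4-ol | C=CC[C@]12C=C(OC)[C@@H](O)[C@](OC)([C@@H]1O[Si](CC)(CC)CC)[C@@H](c1cc(OC)c(OC)c(OC)c1)[C@@H]2C | intermediate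
21 | (1S,4R,5S,6R,7S,8R)-3,5-dimethoxy-7-methyl-1-(prop-2-en-1-yl)-8-[(triethylsilyl)oxy]-6-(3,4,5-trimethoxyphenyl)bicyclo[3.2.1]oct-2-en-4-yl acetate | C=CC[C@]12C=C(OC)[C@@H](OC(C)=O)[C@](OC)([C@@H]1O[Si](CC)(CC)CC)[C@@H](c1cc(OC)c(OC)c(OC)c1)[C@@H]2C | intermediate
22 | (1S,4R,5R,6R,7S,8R)-8-hydroxy-3,5-dimethoxy-7-methyl-1-(prop-2-en-1-yl)-6-(3,4,5-trimethoxyphenyl)bicyclo[3.2.1]oct-2-en-4-yl acetate | C=CC[C@]12C=C(OC)[C@@H](OC(C)=O)[C@](OC)([C@@H]1O)[C@@H](c1cc(OC)c(OC)c(OC)c1)[C@@H]2C | intermediate
23 | (1S,4R,5S,6R,7S)-3,5-dimethoxy-7-methyl-8-oxo-1-(prop-2-en-1-yl)-6-(3,4,5-trimethoxyphenyl)bicyclo[3.2.1]oct-2-en-4-yl acetate | C=CC[C@]12C=C(OC)[C@@H](OC(C)=O)[C@](OC)(C1=O)[C@@H](c1cc(OC)c(OC)c(OC)c1)[C@@H]2C | target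

Total step count: 18. Longest linear sequence: 15 steps (steps 4–6, then 7–18).

Steps most likely to fail

Step 7. The chiral ion pair may discriminate poorly between the two faces of an acyclic aryl diene, and stepwise collapse of the intermediate allyl cation may leak into five-membered-ring or Friedel–Crafts products. The fallback sets out from 5 and 10 and gives up catalyst control: achiral TMSOTf (0.2 equiv) in CH2Cl2 at −78 °C, the known racemic (4+3) cycloaddition of alkoxy-substituted silyloxyallyl cations with dienes, should give the racemic cycloadduct F1. Preparative chromatography on a chiral stationary phase (amylose tris(3,5-dimethylphenylcarbamate), hexane/2-propanol) then separates it into 11, where the route is rejoined, and the unwanted (2R,3S,7S)-enantiomer F2, which is set aside.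

Step 11. Facial selectivity at the exocyclic enolate carbon C1 may be modest under substrate control alone, and the palladium enolate may instead undergo β-hydride elimination or protonation. The fallback sets out from enal 13 and replaces substrate control by ligand control: Me2CuLi in THF at −78 °C followed by allyl chloroformate should trap the enolate on oxygen as the allyl enol carbonate F3. Pd2(dba)3 with 4-tert-butyl-2-[2-(diphenylphosphanyl)phenyl]-4,5-dihydro-1,3-oxazole (whichever antipode gives 15, matched to the substrate) in THF at rt then effects decarboxylative allylation within the ion pair and returns to the route at aldehyde 15.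

Step 14. Palladation of the crowded, tetrasubstituted enol ether may be slow, so that hydrolysis back to the ketone or reaction of Pd(OAc)2 at the terminal alkene takes over. The fallback sets out from 18 and replaces dehydrosilylation by selenoxide elimination: PhSeCl in CH2Cl2 at −78 °C should convert the silyl enol ether into the α-phenylselanyl ketone F4 (either C3 epimer serves). H2O2 with pyridine in CH2Cl2 at 0 °C then oxidises selenium, and syn-elimination towards C2, the only β-hydrogen-bearing carbon, returns to the route at enone 19.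

Further compounds
F1 | step 7 | racemic 5-{[(tert-butyldimethylsilyl)oxy]methyl}-2,7-dimethoxy-3-(3,4,5-trimethoxyphenyl)cyclohept-4-en-1-one (both enantiomers of the all-cis diastereomer) | CO[C@@H]1CC(CO[Si](C)(C)C(C)(C)C)=C[C@H](c2cc(OC)c(OC)c(OC)c2)[C@H](OC)C1=O.CO[C@H]1CC(CO[Si](C)(C)C(C)(C)C)=C[C@@H](c2cc(OC)c(OC)c(OC)c2)[C@@H](OC)C1=O
F2 | step 7 | (2R,3S,7S)-5-{[(tert-butyldimethylsilyl)oxy]methyl}-2,7-dimethoxy-3-(3,4,5-trimethoxyphenyl)cyclohept-4-en-1-one | CO[C@H]1CC(CO[Si](C)(C)C(C)(C)C)=C[C@@H](c2cc(OC)c(OC)c(OC)c2)[C@@H](OC)C1=O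
F3 | step 11 | (E)-[(2S,3R,4S,6R)-4,6-dimethoxy-2-methyl-5-oxo-3-(3,4,5-trimethoxyphenyl)cycloheptylidene]methyl prop-2-en-1-yl carbonate | CO[C@@H]1C/C(=C\OC(=O)OCC=C)[C@@H](C)[C@H](c2cc(OC)c(OC)c(OC)c2)[C@H](OC)C1=O
F4 | step 14 | (1R,3S,5R,6R,7S,8R)-3,5-dimethoxy-7-methyl-3-(phenylselanyl)-1-(prop-2-en-1-yl)-8-[(triethylsilyl)oxy]-6-(3,4,5-trimethoxyphenyl)bicyclo[3.2.1]octan-4-one | C=CC[C@]12C[C@](OC)([Se]c3ccccc3)C(=O)[C@](OC)([C@@H]1O[Si](CC)(CC)CC)[C@@H](c1cc(OC)c(OC)c(OC)c1)[C@@H]2C
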